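**Plan**

1. Retrosynthesis: remove two TBS groups; cut the side-chain C5′=C6′ (E) alkene by cross-metathesis into tertiary vinyl carbinol 7 and allyl-bearing butenolide 26; cut the furanone at C2–C3 and O1–C5 into CO2 and the (Z)-iodoalkene/allylic chloride 23; take 23 back to alkynediol 18, enoate 16 and 3-(trimethylsilyl)propynal.
2. Forward: the cyclohexene ring comes intact from dihydro-β-ionone; the C5–C6′ chain is built first; the only ring formed, the furan-2(5H)-one, arises in step 17; the two halves are then joined by cross-metathesis and desilylated.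
3. Enabling feature: in the 4-(hydroxymethyl)furan-2(5H)-one, C2 and the C5 stereocentre lie cis across C3=C4 and C4 is fully substituted, so a (Z)-alkenyl anion at C3 carrying a leaving group at C5 can take up CO2 as the C2(=O)–O1 unit.
4. Stereochemistry: C7′ (S) from Sharpless epoxidation; C5 (S) from Brown allylation followed by two SN2 inversions (chlorination, lactonisation); the 2′Z alkene from Still–Gennari olefination; the iodoalkene geometry from chelation-controlled anti-carbomagnesiation; the 5′E alkene from cross-metathesis.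

Key step: step 17

Remark: furanone atoms are numbered O1, C2(=O), C3, C4, C5 and the side chain C1′–C9′ from C5; (−)-Ipc2B(allyl), 3-(trimethylsilyl)propynal, the Still–Gennari phosphonoacetate, dihydro-β-ionone and the silylmethyl Grignard reagent are taken as purchasable or stock reagents.

**Step 1**
Reactants: 1 dihydro-β-ionone; 2 triethyl phosphonoacetate
Product: 3 ethyl (2E)-3-methyl-5-(2,6,6-trimethylcyclohex-1-en-1-yl)pent-2-enoate
Conditions: NaH, THF, 0 °C → reflux; minor Z isomer removed by chromatography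
Reagents that add atoms: none
Why: Horner–Wadsworth–Emmons olefination of the methyl ketone with a stabilised phosphonate anion should give mainly the (E)-enoate.

**Step 2**
Reactants: 3
Product: 4 (2E)-3-methyl-5-(2,6,6-trimethylcyclohex-1-en-1-yl)pent-2-en-1-ol
Conditions: DIBAL-H (2.2 equiv), CH2Cl2, −78 → 0 °C; Rochelle salt
Reagents that add atoms: none
Why: 1,2-reduction of the enoate by DIBAL-H should give the allylic alcohol without touching either alkene.

**Step 3**
Reactants: 4
Product: 5 [(2S,3S)-3-methyl-3-[2-(2,6,6-trimethylcyclohex-1-en-1-yl)ethyl]oxiran-2-yl]methanol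
Conditions: Ti(OiPr)4 (10 mol%), L-(+)-diethyl tartrate (12 mol%), t-BuOOH, 4 Å MS, CH2Cl2, −20 °C
Reagents that add atoms: tert-butyl hydroperoxide (CC(C)(C)OO)
Why: Sharpless asymmetric epoxidation acts only on the allylic-alcohol alkene, and the L-(+)-tartrate catalyst should deliver oxygen to the face that gives the (2S,3S)-epoxide, which fixes the future C7′ configuration.

**Step 4**
Reactants: 5
Product: 6 (2R,3S)-2-(iodomethyl)-3-methyl-3-[2-(2,6,6-trimethylcyclohex-1-en-1-yl)ethyl]oxirane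
Conditions: I2, PPh3, imidazole, Et2O/MeCN, 0 °C
Reagents that add atoms: iodine (II)
Why: Appel-type (Garegg–Samuelsson) iodination of the primary alcohol under imidazole buffering should leave the epoxide intact; the descriptor at C2 changes only by priority.

**Step 5**
Reactants: 6
Product: 7 (3S)-3-methyl-5-(2,6,6-trimethylcyclohex-1-en-1-yl)pent-1-en-3-ol
Conditions: Zn dust, AcOH, EtOH, 0 °C → rt
Reagents that add atoms: none
Why: zinc insertion into the C–I bond and β-elimination open the epoxide (reductive ring opening of a 2,3-epoxy iodide) to the tertiary allylic alcohol; the C3–O bond is not touched, so the configuration is retained.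

**Step 6**
Reactants: 8 3-(trimethylsilyl)prop-2-ynal
Product: 10 (3S)-1-(trimethylsilyl)hex-5-en-1-yn-3-ol, via borinate ester 9 (not isolated)
Conditions: (−)-Ipc2B(allyl) (1.2 equiv), Et2O, −78 °C; then 3 M NaOH, 30% H2O2, 0 °C → rt
Reagents that add atoms: (−)-B-allyldiisopinocampheylborane (C=CCB([C@@H]1C[C@@H]2C[C@H]([C@H]1C)C2(C)C)[C@@H]1C[C@@H]2C[C@H]([C@H]1C)C2(C)C)
Why: Brown allylboration through a chair Zimmerman–Traxler transition state; the (+)-α-pinene-derived reagent should add allyl to the Si face of the ynal and so set the (S)-carbinol, the future C5.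

**Step 7**
Reactants: 10
Product: 11 tert-butyldimethyl{[(3S)-1-(trimethylsilyl)hex-5-en-1-yn-3-yl]oxy}silane
Conditions: TBSCl, imidazole, DMF, rt
Reagents that add atoms: tert-butyldimethylsilyl chloride (CC(C)(C)[Si](C)(C)Cl)
Why: standard silylation of the secondary alcohol protects it against β-elimination in the later olefination.

**Step 8**
Reactants: 11
Product: 13 (3S)-3-[(tert-butyldimethylsilyl)oxy]-5-(trimethylsilyl)pent-4-ynal, via secondary ozonide 12 (not isolated)
Conditions: O3, CH2Cl2, −78 °C (Sudan III end point); then PPh3, −78 °C → rt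
Reagents that add atoms: ozone ([O-][O+]=O)
Why: ozonolysis with reductive work-up; the terminal alkene reacts far faster than the silyl alkyne.

**Step 9**
Reactants: 14 methyl 2-[bis(2,2,2-trifluoroethoxy)phosphoryl]acetate
Product: 15 methyl 2-[bis(2,2,2-trifluoroethoxy)phosphoryl]pent-4-enoate (racemic)
Conditions: NaH, DMF, 0 °C; allyl bromide (0.9 equiv), 0 °C → rt
Reagents that add atoms: allyl bromide (C=CCBr)
Why: C-alkylation of the phosphonoacetate sodium salt; a deficit of halide limits dialkylation.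

**Step 10**
Reactants: 13; 15
Product: 16 methyl (2Z,5S)-5-[(tert-butyldimethylsilyl)oxy]-2-(prop-2-en-1-yl)-7-(trimethylsilyl)hept-2-en-6-ynoate
Conditions: 15, KHMDS, 18-crown-6, THF, −78 °C; then 13, −78 °C
Reagents that add atoms: none
Why: Still–Gennari olefination with the electron-poor trifluoroethyl phosphonate should give the kinetic (Z)-trisubstituted enoate (ester cis to the aldehyde-derived CH2), and −78 °C protects the β-silyloxy aldehyde from elimination.

**Step 11**
Reactants: 16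
Product: 17 (2Z,5S)-5-[(tert-butyldimethylsilyl)oxy]-2-(prop-2-en-1-yl)-7-(trimethylsilyl)hept-2-en-6-yn-1-ol
Conditions: DIBAL-H (2.2 equiv), CH2Cl2, −78 °C; Rochelle salt
Reagents that add atoms: none
Why: 1,2-reduction of the enoate gives the allylic alcohol with the alkene geometry unchanged.

**Step 12**
Reactants: 17
Product: 18 (2Z,5S)-2-(prop-2-en-1-yl)hept-2-en-6-yne-1,5-diol
Conditions: TBAF (2.5 equiv), THF, 0 °C → rt
Reagents that add atoms: none
Why: fluoride should cleave both the O–TBS and the alkynyl C–TMS bond, freeing the propargylic hydroxyl needed to direct the next step.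

**Step 13**
Reactants: 18
Product: 20 (2Z,5S,6E)-6-{[dimethyl(propan-2-yloxy)silyl]methyl}-7-iodo-2-(prop-2-en-1-yl)hepta-2,6-diene-1,5-diol (iodine cis to C5), via alkenylmagnesium chelate 19 (not isolated)
Conditions: (iPrO)Me2SiCH2MgCl (5 equiv), CuI (20 mol%), THF, 0 °C → rt; then I2 in THF, −78 → 0 °C; aq. Na2S2O3
Reagents that add atoms: [(isopropoxydimethylsilyl)methyl]magnesium chloride (CC(C)O[Si](C)(C)C[Mg]Cl); iodine (II)
Why: copper-catalysed anti-carbomagnesiation of the propargylic alkoxide should put the silylmethyl group on the internal carbon and magnesium on the terminal carbon, held cis to the alkoxide in a five-membered chelate; iodinolysis with retention then gives the iodoalkene with iodine cis to the carbinol (precedent: the MeMgBr/CuI/I2 route to (Z)-3-iodo-2-methylallyl alcohols).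

**Step 14**
Reactants: 20
Product: 21 (2Z,5S,6Z)-6-(hydroxymethyl)-7-iodo-2-(prop-2-en-1-yl)hepta-2,6-diene-1,5-diol
Conditions: 30% H2O2, KF, KHCO3, THF/MeOH, rt
Reagents that add atoms: hydrogen peroxide (OO)
Why: Tamao–Kumada oxidation converts the alkoxysilyl C–Si bond into C–OH by a peroxide 1,2-shift at silicon, without allylic transposition and without touching the iodoalkene.

**Step 15**
Reactants: 21
Product: 22 (1Z,3S,5Z)-7-[(tert-butyldimethylsilyl)oxy]-2-{[(tert-butyldimethylsilyl)oxy]methyl}-1-iodo-6-(prop-2-en-1-yl)hepta-1,5-dien-3-ol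
Conditions: TBSCl (2.1 equiv), imidazole, CH2Cl2, −20 → 0 °C
Reagents that add atoms: tert-butyldimethylsilyl chloride (CC(C)(C)[Si](C)(C)Cl)
Why: the two primary allylic hydroxyls should silylate well before the hindered secondary one.

**Step 16**
Reactants: 22
Product: 23 tert-butyl{[(2Z,5R,6Z)-6-({[tert-butyl(dimethyl)silyl]oxy}methyl)-5-chloro-7-iodo-2-(prop-2-en-1-yl)hepta-2,6-dien-1-yl]oxy}dimethylsilane
Conditions: PPh3, hexachloroacetone, CH2Cl2, −20 → 0 °C
Reagents that add atoms: hexachloroacetone (O=C(C(Cl)(Cl)Cl)C(Cl)(Cl)Cl)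
Why: Appel-type chlorination through the alkoxyphosphonium salt should proceed by SN2 with inversion to the (R)-chloride; SN2′ and ionisation are disfavoured because the allylic alkene is electron-poor and carries iodine at its far end.

**Step 17**
Reactants: 23
Product: 26 (5S)-4-{[(tert-butyldimethylsilyl)oxy]methyl}-5-[(2Z)-3-{[(tert-butyldimethylsilyl)oxy]methyl}hexa-2,5-dien-1-yl]furan-2(5H)-one, via alkenyllithium 24 (not isolated), via lithium carboxylate 25 (not isolated)
Conditions: t-BuLi (2.1 equiv), Et2O, −100 °C, 10 min; dry CO2, −100 → −78 °C; then DMPU/THF, rt → 45 °C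
Reagents that add atoms: carbon dioxide (O=C=O)
Why: Iodine–lithium exchange with retention gives alkenyllithium 24, which adds to CO2 (C2–C3 bond) to give the lithium (Z)-γ-chloro-enoate 25; on warming, the carboxylate oxygen, held cis to C5 across C3=C4, displaces chloride intramolecularly (O1–C5 bond), a formal (3+2) annulation of a vinyl-anion/allyl-cation synthon with CO2. The closest known reactions are the carboxylation of alkenyllithiums and the lactonisation of (Z)-4-halo-2-enoates by carboxylate SN2 displacement. The furanone ring closes in the 5-exo-tet mode. The C5 stereocentre is set by stereospecific inversion of the (R)-chloride and should come out (S). The step needs exchange to outrun attack on C–Cl (t-BuLi at −100 °C), no elimination to an allene (C4 is fully substituted), no 1,4 O→C silyl shift (the CH2OTBS group is trans to lithium), and ring closure without SN1 or SN2′ leakage (the allylic system is electron-poor and the nucleophile is tethered).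

**Step 18**
Reactants: 26; 7
Product: 27 (5S)-4-{[(tert-butyldimethylsilyl)oxy]methyl}-5-[(2Z,5E,7S)-3-{[(tert-butyldimethylsilyl)oxy]methyl}-7-hydroxy-7-methyl-9-(2,6,6-trimethylcyclohex-1-en-1-yl)nona-2,5-dien-1-yl]furan-2(5H)-one
Conditions: 7 (3 equiv), Hoveyda–Grubbs II (10 mol%), 1,4-benzoquinone (cat.), CH2Cl2, 40 °C
Reagents that add atoms: none
Why: cross-metathesis of the terminal allyl group with the tertiary allylic alcohol, which does not homodimerise, should give the (E)-alkene; the trisubstituted, tetrasubstituted and butenolide alkenes are inert.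

**Step 19**
Reactants: 27
Product: 28 (5S)-4-(hydroxymethyl)-5-[(2Z,5E,7S)-7-hydroxy-3-(hydroxymethyl)-7-methyl-9-(2,6,6-trimethylcyclohex-1-en-1-yl)nona-2,5-dien-1-yl]furan-2(5H)-one (CNP0133996.1)
Conditions: HF·pyridine, pyridine, THF, 0 °C → rt
Reagents that add atoms: none
Why: buffered fluoride desilylation of the two primary TBS ethers avoids base, so the acidic C5–H of the butenolide should not epimerise and the tertiary allylic alcohol should survive.

**Compound list**

1 | dihydro-β-ionone | CC1=C(CCC(C)=O)C(C)(C)CCC1 | starting material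
2 | triethyl phosphonoacetate | CCOC(=O)CP(=O)(OCC)OCC | starting material
3 | ethyl (2E)-3-methyl-5-(2,6,6-trimethylcyclohex-1-en-1-yl)pent-2-enoate | CC1=C(CC/C(C)=C/C(=O)OCC)C(C)(C)CCC1 | intermediate
4 | (2E)-3-methyl-5-(2,6,6-trimethylcyclohex-1-en-1-yl)pent-2-en-1-ol | CC1=C(CC/C(C)=C/CO)C(C)(C)CCC1 | intermediate
5 | [(2S,3S)-3-methyl-3-[2-(2,6,6-trimethylcyclohex-1-en-1-yl)ethyl]oxiran-2-yl]methanol | OC[C@@H]1O[C@@]1(C)CCC2=C(C)CCCC2(C)C | intermediate
6 | (2R,3S)-2-(iodomethyl)-3-methyl-3-[2-(2,6,6-trimethylcyclohex-1-en-1-yl)ethyl]oxirane | IC[C@@H]1O[C@@]1(C)CCC2=C(C)CCCC2(C)C | intermediate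
7 | (3S)-3-methyl-5-(2,6,6-trimethylcyclohex-1-en-1-yl)pent-1-en-3-ol | C=C[C@@](C)(O)CCC1=C(C)CCCC1(C)C | intermediate
8 | 3-(trimethylsilyl)prop-2-ynal | C[Si](C)(C)C#CC=O | starting material
9 | bis(isopinocampheyl)borinate ester of 10 | C=CC[C@H](OB([C@@H]1C[C@@H]2C[C@H]([C@H]1C)C2(C)C)[C@@H]1C[C@@H]2C[C@H]([C@H]1C)C2(C)C)C#C[Si](C)(C)C | intermediate
10 | (3S)-1-(trimethylsilyl)hex-5-en-1-yn-3-ol | C=CC[C@H](O)C#C[Si](C)(C)C | intermediate
11 | tert-butyldimethyl{[(3S)-1-(trimethylsilyl)hex-5-en-1-yn-3-yl]oxy}silane | C=CC[C@H](O[Si](C)(C)C(C)(C)C)C#C[Si](C)(C)C | intermediate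
12 | secondary ozonide (1,2,4-trioxolane) of 11, mixture at the ring carbon | O1OC(C[C@H](O[Si](C)(C)C(C)(C)C)C#C[Si](C)(C)C)OC1 | intermediate
13 | (3S)-3-[(tert-butyldimethylsilyl)oxy]-5-(trimethylsilyl)pent-4-ynal | O=CC[C@H](O[Si](C)(C)C(C)(C)C)C#C[Si](C)(C)C | intermediate
14 | methyl 2-[bis(2,2,2-trifluoroethoxy)phosphoryl]acetate | COC(=O)CP(=O)(OCC(F)(F)F)OCC(F)(F)F | starting material
15 | methyl 2-[bis(2,2,2-trifluoroethoxy)phosphoryl]pent-4-enoate (racemic) | COC(=O)C(CC=C)P(=O)(OCC(F)(F)F)OCC(F)(F)F | intermediate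
16 | methyl (2Z,5S)-5-[(tert-butyldimethylsilyl)oxy]-2-(prop-2-en-1-yl)-7-(trimethylsilyl)hept-2-en-6-ynoate | COC(=O)/C(CC=C)=C\C[C@H](O[Si](C)(C)C(C)(C)C)C#C[Si](C)(C)C | intermediate
17 | (2Z,5S)-5-[(tert-butyldimethylsilyl)oxy]-2-(prop-2-en-1-yl)-7-(trimethylsilyl)hept-2-en-6-yn-1-ol | OC/C(CC=C)=C\C[C@H](O[Si](C)(C)C(C)(C)C)C#C[Si](C)(C)C | intermediate
18 | (2Z,5S)-2-(prop-2-en-1-yl)hept-2-en-6-yne-1,5-diol | OC/C(CC=C)=C\C[C@H](O)C#C | intermediate
19 | alkenylmagnesium chelate (bis-alkoxide, Mg cis to the C5 alkoxide) | Cl[Mg]OC/C(CC=C)=C\C[C@H](O[Mg]Cl)/C(C[Si](C)(C)OC(C)C)=C\[Mg]Cl | intermediate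
20 | (2Z,5S,6E)-6-{[dimethyl(propan-2-yloxy)silyl]methyl}-7-iodo-2-(prop-2-en-1-yl)hepta-2,6-diene-1,5-diol | OC/C(CC=C)=C\C[C@H](O)/C(C[Si](C)(C)OC(C)C)=C\I | intermediate
21 | (2Z,5S,6Z)-6-(hydroxymethyl)-7-iodo-2-(prop-2-en-1-yl)hepta-2,6-diene-1,5-diol | OC/C(CC=C)=C\C[C@H](O)/C(CO)=C\I | intermediate
22 | (1Z,3S,5Z)-7-[(tert-butyldimethylsilyl)oxy]-2-{[(tert-butyldimethylsilyl)oxy]methyl}-1-iodo-6-(prop-2-en-1-yl)hepta-1,5-dien-3-ol | CC(C)(C)[Si](C)(C)OC/C(CC=C)=C\C[C@H](O)/C(CO[Si](C)(C)C(C)(C)C)=C\I | intermediate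
23 | tert-butyl{[(2Z,5R,6Z)-6-({[tert-butyl(dimethyl)silyl]oxy}methyl)-5-chloro-7-iodo-2-(prop-2-en-1-yl)hepta-2,6-dien-1-yl]oxy}dimethylsilane | CC(C)(C)[Si](C)(C)OC/C(CC=C)=C\C[C@@H](Cl)/C(CO[Si](C)(C)C(C)(C)C)=C\I | intermediate
24 | alkenyllithium from 23 (Li in place of I, cis to the C–Cl carbon) | CC(C)(C)[Si](C)(C)OC/C(CC=C)=C\C[C@@H](Cl)/C(CO[Si](C)(C)C(C)(C)C)=C\[Li] | intermediate
25 | lithium (2Z,4R,6Z)-8-[(tert-butyldimethylsilyl)oxy]-3-{[(tert-butyldimethylsilyl)oxy]methyl}-4-chloro-7-(prop-2-en-1-yl)octa-2,6-dienoate | CC(C)(C)[Si](C)(C)OC/C(CC=C)=C\C[C@@H](Cl)/C(CO[Si](C)(C)C(C)(C)C)=C\C(=O)[O-].[Li+] | intermediate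
26 | (5S)-4-{[(tert-butyldimethylsilyl)oxy]methyl}-5-[(2Z)-3-{[(tert-butyldimethylsilyl)oxy]methyl}hexa-2,5-dien-1-yl]furan-2(5H)-one | CC(C)(C)[Si](C)(C)OC/C(CC=C)=C\C[C@@H]1OC(=O)C=C1CO[Si](C)(C)C(C)(C)C | intermediate
27 | (5S)-4-{[(tert-butyldimethylsilyl)oxy]methyl}-5-[(2Z,5E,7S)-3-{[(tert-butyldimethylsilyl)oxy]methyl}-7-hydroxy-7-methyl-9-(2,6,6-trimethylcyclohex-1-en-1-yl)nona-2,5-dien-1-yl]furan-2(5H)-one | CC1=C(CC[C@](C)(O)/C=C/C/C(CO[Si](C)(C)C(C)(C)C)=C/C[C@@H]2OC(=O)C=C2CO[Si](C)(C)C(C)(C)C)C(C)(C)CCC1 | intermediate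
28 | (5S)-4-(hydroxymethyl)-5-[(2Z,5E,7S)-7-hydroxy-3-(hydroxymethyl)-7-methyl-9-(2,6,6-trimethylcyclohex-1-en-1-yl)nona-2,5-dien-1-yl]furan-2(5H)-one | CC1=C(CC[C@](C)(O)/C=C/C/C(=C/C[C@@H]2OC(=O)C=C2CO)CO)C(C)(C)CCC1 | target

**Count and risks**

Total steps: 19. Longest linear sequence: 13 steps (8 → 28 through steps 6–8 and 10–19).

Step 17 (key step). What may go wrong: the alkenyllithium is protonated or attacks the allylic chloride before carboxylation, or the lithium carboxylate closes slowly so that the chloride epimerises or eliminates. Fallback: set out from alcohol 22 and close the ring by palladium-catalysed carbonylative lactonisation (PdCl2(PPh3)2 cat., CO 1 atm, Et3N, THF, 50 °C). Oxidative addition into the C–I bond, CO insertion and capture of the acylpalladium by the cis C5 hydroxyl should give 26 directly; the C5–O bond is not touched, so the (S) configuration of 22 is kept, and the route is rejoined at 26.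

Step 13. What may go wrong: the bulky silylmethyl Grignard reagent adds sluggishly or without regiocontrol, or iodine cleaves the allylic C–Si bond during iodinolysis. Fallback: set out from 17. HF·pyridine/pyridine in THF removes only the O-silyl group to give the C-silyl diol (2Z,5S)-2-(prop-2-en-1-yl)-7-(trimethylsilyl)hept-2-en-6-yne-1,5-diol F1. Titanocene-catalysed hydromagnesiation (i-BuMgBr, Cp2TiCl2 cat., Et2O) adds H–Mg syn with magnesium on the carbon next to the carbinol, giving the alkenylmagnesium species F2. Gaseous formaldehyde then traps it as the vinylsilane triol (2Z,5S,6Z)-6-(hydroxymethyl)-2-(prop-2-en-1-yl)-7-(trimethylsilyl)hepta-2,6-diene-1,5-diol F3, with silicon cis to C5. Ipso-iododesilylation with N-iodosuccinimide (MeCN/ClCH2CN, 0 °C) with retention should return the route at triol 21.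

Step 16. What may go wrong: ionisation, SN2′ attack or elimination during chlorination erodes the configuration at the allylic carbon or gives a diene. Fallback: set out from 22. Mitsunobu inversion (4-nitrobenzoic acid, PPh3, DIAD, THF) gives the inverted 4-nitrobenzoate F4; K2CO3 in MeOH gives the (1Z,3R,5Z)-alcohol F5; MsCl/Et3N at −20 °C gives the (R)-mesylate F6. The exchange/carboxylation of step 17 is then applied to F6 and runs through the alkenyllithium F7 and the lithium carboxylate F8; ring closure with a single inversion rejoins the route at 26.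

**Further compounds**

F0 | step 17 | none | none
F1 | step 13 | (2Z,5S)-2-(prop-2-en-1-yl)-7-(trimethylsilyl)hept-2-en-6-yne-1,5-diol | OC/C(CC=C)=C\C[C@H](O)C#C[Si](C)(C)C
F2 | step 13 | alkenylmagnesium species from hydromagnesiation of F1 (Mg on C6, Si cis to C5) | Br[Mg]OC/C(CC=C)=C\C[C@H](O[Mg]Br)/C([Mg]Br)=C\[Si](C)(C)C
F3 | step 13 | (2Z,5S,6Z)-6-(hydroxymethyl)-2-(prop-2-en-1-yl)-7-(trimethylsilyl)hepta-2,6-diene-1,5-diol | OC/C(CC=C)=C\C[C@H](O)/C(CO)=C\[Si](C)(C)C
F4 | step 16 | (1Z,3R,5Z)-7-[(tert-butyldimethylsilyl)oxy]-2-{[(tert-butyldimethylsilyl)oxy]methyl}-1-iodo-6-(prop-2-en-1-yl)hepta-1,5-dien-3-yl 4-nitrobenzoate | CC(C)(C)[Si](C)(C)OC/C(CC=C)=C\C[C@@H](OC(=O)c1ccc(cc1)[N+](=O)[O-])/C(CO[Si](C)(C)C(C)(C)C)=C\I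
F5 | step 16 | (1Z,3R,5Z)-7-[(tert-butyldimethylsilyl)oxy]-2-{[(tert-butyldimethylsilyl)oxy]methyl}-1-iodo-6-(prop-2-en-1-yl)hepta-1,5-dien-3-ol | CC(C)(C)[Si](C)(C)OC/C(CC=C)=C\C[C@@H](O)/C(CO[Si](C)(C)C(C)(C)C)=C\I
F6 | step 16 | (1Z,3R,5Z)-7-[(tert-butyldimethylsilyl)oxy]-2-{[(tert-butyldimethylsilyl)oxy]methyl}-1-iodo-6-(prop-2-en-1-yl)hepta-1,5-dien-3-yl methanesulfonate | CC(C)(C)[Si](C)(C)OC/C(CC=C)=C\C[C@@H](OS(C)(=O)=O)/C(CO[Si](C)(C)C(C)(C)C)=C\I
F7 | step 16 | alkenyllithium from F6 (Li in place of I) | CC(C)(C)[Si](C)(C)OC/C(CC=C)=C\C[C@@H](OS(C)(=O)=O)/C(CO[Si](C)(C)C(C)(C)C)=C\[Li]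
F8 | step 16 | lithium (Z)-enoate from F7 bearing the (R)-mesylate | CC(C)(C)[Si](C)(C)OC/C(CC=C)=C\C[C@@H](OS(C)(=O)=O)/C(CO[Si](C)(C)C(C)(C)C)=C\C(=O)[O-].[Li+]
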